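**Remark on the chemistry:** flavanone numbering is used (O1, C2, C3, C4, C4a, C5–C8, C8a; ring A = benzo ring, ring B = 2-aryl ring, ring C = pyranone). The target is read as the (2S)-flavanone with an E side-chain alkene.

## Retrosynthetic overview

1. Ring C is cut at C3–C4 and O1–C8a. This gives a ring-A 2-fluoroaryl N-methoxy-N-methylamide (C4 acyl on C4a, F on C8a, side chain on C8) and a ring-B C,O-dianion LiCH2–CH(OLi)Ar (C3–C2–O1) made from an (R)-chlorohydrin.
2. Enabling feature: O1 and C3 both sit on C2, and the C4 carbonyl sits on C4a, ortho to C8a of ring A. A β-oxido carbanion can therefore acylate at C3, and the aryl ketone so formed activates C8a–F for SNAr by O1. The C2–O1 and C2–C3 bonds are never broken, so the stereocentre is carried through.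
3. C2 is set by asymmetric transfer hydrogenation of an α-chloro ketone. The C8 chain comes from fluorine/methoxy-directed metalation, prenylation and E-selective SeO2 hydroxylation; C4 comes from Br/Li exchange and carbamoylation.
4. Ring order: rings A and B are bought as benzenes; ring C is the only ring formed, in the key step; acid solvolysis of the MOM and silyl ethers ends the route.

Key step: step 7

## Route

**Step 1**
Reactants: 1 1-bromo-2-fluoro-4-methoxybenzene
Product: 3 1-bromo-2-fluoro-4-methoxy-3-(3-methylbut-2-en-1-yl)benzene, via aryllithium 2 (not isolated)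
Conditions: LiN(i-Pr)2 (1.1 equiv), THF, −78 °C; then CuBr·SMe2 (10 mol %), prenyl bromide, −78 to −40 °C
Reagents that add atoms: prenyl bromide (1-bromo-3-methylbut-2-ene), CC(C)=CCBr
Why: Directed ortho-metalation should remove the most acidic ring proton, the one flanked by F and OMe, without touching C–Br, and copper-catalysed allylic substitution of the aryllithium on prenyl bromide should occur at the unhindered primary carbon (SN2, not SN2′).

**Step 2**
Reactants: 3 1-bromo-2-fluoro-4-methoxy-3-(3-methylbut-2-en-1-yl)benzene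
Product: 4 (E)-4-(3-bromo-2-fluoro-6-methoxyphenyl)-2-methylbut-2-en-1-ol
Conditions: SeO2 (0.5 equiv), t-BuOOH (3 equiv, in decane), CH2Cl2, 0 to 25 °C
Reagents that add atoms: selenium dioxide, O=[Se]=O (catalytic oxygen carrier); tert-butyl hydroperoxide, CC(C)(C)OO (terminal source of the oxygen)
Why: Sharpless–Umbreit allylic oxidation (ene reaction, then [2,3]-sigmatropic shift) should hydroxylate the methyl group trans to the chain at the more substituted alkene terminus, which fixes the E geometry of the side chain; any over-oxidised enal would be removed by chromatography.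

**Step 3**
Reactants: 4 (E)-4-(3-bromo-2-fluoro-6-methoxyphenyl)-2-methylbut-2-en-1-ol
Product: 5 {[(E)-4-(3-bromo-2-fluoro-6-methoxyphenyl)-2-methylbut-2-en-1-yl]oxy}(tert-butyl)dimethylsilane
Conditions: TBSCl, imidazole, CH2Cl2, 25 °C
Reagents that add atoms: tert-butyldimethylsilyl chloride (TBSCl), CC(C)(C)[Si](C)(C)Cl
Why: Standard silyl ether formation on a primary alcohol masks the only acidic proton before the organolithium steps.

**Step 4**
Reactants: 5 {[(E)-4-(3-bromo-2-fluoro-6-methoxyphenyl)-2-methylbut-2-en-1-yl]oxy}(tert-butyl)dimethylsilane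
Product: 7 3-[(E)-4-(tert-butyldimethylsilyloxy)-3-methylbut-2-en-1-yl]-2-fluoro-N,4-dimethoxy-N-methylbenzamide, via aryllithium 6 (not isolated)
Conditions: n-BuLi (1.05 equiv), THF, −78 °C; cannulated into ClC(O)N(OMe)Me (1.5 equiv), THF, −78 °C
Reagents that add atoms: N-methoxy-N-methylcarbamoyl chloride, CON(C)C(=O)Cl
Why: Bromine–lithium exchange is faster than any deprotonation at −78 °C, and inverse addition of the ortho-fluoroaryllithium to the carbamoyl chloride (nucleophilic acyl substitution) should give the Weinreb amide before LiF loss or a second addition can occur.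

**Step 5**
Reactants: 8 2-chloro-1-(3,4-dihydroxyphenyl)ethan-1-one
Product: 9 1-[3,4-bis(methoxymethoxy)phenyl]-2-chloroethan-1-one
Conditions: MOMCl (2.6 equiv), i-Pr2NEt (3.0 equiv), CH2Cl2, 0 to 25 °C
Reagents that add atoms: chloromethyl methyl ether (MOMCl), COCCl
Why: O-alkylation of both phenols by the highly reactive α-chloro ether under a hindered amine base (Williamson-type etherification) should outrun any reaction at the chloro ketone.

**Step 6**
Reactants: 9 1-[3,4-bis(methoxymethoxy)phenyl]-2-chloroethan-1-one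
Product: 10 (R)-1-[3,4-bis(methoxymethoxy)phenyl]-2-chloroethan-1-ol
Conditions: RuCl[(S,S)-TsDPEN](p-cymene) (1 mol %), HCO2H/Et3N (5:2), EtOAc, 25 °C
Reagents that add atoms: none
Why: Noyori–Ikariya asymmetric transfer hydrogenation sets the carbinol stereocentre through ligand-controlled hydride delivery to one ketone face (the sense that gives (S)-1-arylethanols corresponds here to R because CH2Cl outranks aryl), and the acidic medium keeps the chlorohydrin from closing to the epoxide.

**Step 7**
Reactants: 10 (R)-1-[3,4-bis(methoxymethoxy)phenyl]-2-chloroethan-1-ol; 7 3-[(E)-4-(tert-butyldimethylsilyloxy)-3-methylbut-2-en-1-yl]-2-fluoro-N,4-dimethoxy-N-methylbenzamide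
Product: 15 (S)-2-[3,4-bis(methoxymethoxy)phenyl]-8-[(E)-4-(tert-butyldimethylsilyloxy)-3-methylbut-2-en-1-yl]-7-methoxychroman-4-one, via lithium alkoxide 11 (not isolated), via C,O-dilithio reagent 12 (not isolated), via tetrahedral adduct 13 (not isolated), via oxido ketone 14 (not isolated)
Conditions: 10 (1.3 equiv), n-BuLi (1.3 equiv), THF, −78 °C; LiC10H8 (lithium naphthalenide, 2.6 equiv), −78 °C; 7 (1.0 equiv), −78 °C; AcOH (1.6 equiv), −78 to 0 °C; DMPU, 40 °C
Reagents that add atoms: none
Why: Deprotonation of 10 and two-electron reductive cleavage of its C–Cl bond by LiC10H8 give the C,O-dilithio reagent 12, whose carbanion C3 adds once to the amide 7 (C3–C4, chelated adduct 13); the measured amount of AcOH then collapses 13 to the ortho-fluoroaryl ketone while the C2 alkoxide stays lithiated (14), and on warming this alkoxide displaces fluoride at C8a by addition–elimination (O1–C8a), the new C4 carbonyl ortho to C8a stabilising the Meisenheimer intermediate. The closest known reaction types are the trapping of β-oxido organolithiums made from chlorohydrins by reductive lithiation, the single acylation of alkyllithiums by N-methoxy-N-methylamides, and the intramolecular SNAr etherification of β-hydroxy ortho-fluoroaryl ketones to chroman-4-ones. Ring C, the only ring formed, closes as a six-membered ring by intramolecular addition–elimination at the aromatic carbon C8a (6-exo-trig with respect to the C8a=C8 bond). No stereocentre is created: C2 is brought in from 10 and neither its C–O nor its C–C bond is broken, so the (R)-chlorohydrin maps onto the (2S)-flavanone, the descriptor changing only because the substituent priorities change. The step needs carbonyl addition ahead of attack at C–F, a single addition, and ring closure ahead of β-elimination of 12, aldol-type dehydration of 14 or base-induced opening of 15: the oxido group of 12 is no leaving group at −78 °C, the amide chelate secures single addition, the C–F bond becomes labile only once the ketone is unmasked, and because the one remaining alkoxide equivalent ends as LiF the mixture should finish close to neutral.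

**Step 8**
Reactants: 15 (S)-2-[3,4-bis(methoxymethoxy)phenyl]-8-[(E)-4-(tert-butyldimethylsilyloxy)-3-methylbut-2-en-1-yl]-7-methoxychroman-4-one
Product: 16 (S)-2-(3,4-dihydroxyphenyl)-8-[(E)-4-hydroxy-3-methylbut-2-en-1-yl]-7-methoxychroman-4-one
Conditions: HCl (2 M in MeOH), THF, 40 °C
Reagents that add atoms: none
Why: Acid-catalysed acetal exchange and silyl ether solvolysis should remove both aryl MOM groups and the primary silyl group in one operation, under conditions where the flavanone stereocentre (labile only to base) and the methyl ether should persist.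

## Compound list

1 | 1-bromo-2-fluoro-4-methoxybenzene (4-bromo-3-fluoroanisole) | COc1ccc(Br)c(F)c1 | starting material
2 | (3-bromo-2-fluoro-6-methoxyphenyl)lithium | COc1ccc(Br)c(F)c1[Li] | intermediate (not isolated)
3 | 1-bromo-2-fluoro-4-methoxy-3-(3-methylbut-2-en-1-yl)benzene | COc1ccc(Br)c(F)c1CC=C(C)C | intermediate
4 | (E)-4-(3-bromo-2-fluoro-6-methoxyphenyl)-2-methylbut-2-en-1-ol | COc1ccc(Br)c(F)c1C/C=C(\C)CO | intermediate
5 | {[(E)-4-(3-bromo-2-fluoro-6-methoxyphenyl)-2-methylbut-2-en-1-yl]oxy}(tert-butyl)dimethylsilane | COc1ccc(Br)c(F)c1C/C=C(\C)CO[Si](C)(C)C(C)(C)C | intermediate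
6 | {3-[(E)-4-(tert-butyldimethylsilyloxy)-3-methylbut-2-en-1-yl]-2-fluoro-4-methoxyphenyl}lithium | COc1ccc([Li])c(F)c1C/C=C(\C)CO[Si](C)(C)C(C)(C)C | intermediate (not isolated)
7 | 3-[(E)-4-(tert-butyldimethylsilyloxy)-3-methylbut-2-en-1-yl]-2-fluoro-N,4-dimethoxy-N-methylbenzamide | COc1ccc(C(=O)N(C)OC)c(F)c1C/C=C(\C)CO[Si](C)(C)C(C)(C)C | intermediate
8 | 2-chloro-1-(3,4-dihydroxyphenyl)ethan-1-one | O=C(CCl)c1ccc(O)c(O)c1 | starting material
9 | 1-[3,4-bis(methoxymethoxy)phenyl]-2-chloroethan-1-one | COCOc1ccc(C(=O)CCl)cc1OCOC | intermediate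
10 | (R)-1-[3,4-bis(methoxymethoxy)phenyl]-2-chloroethan-1-ol | O[C@H](c1ccc(OCOC)c(OCOC)c1)CCl | intermediate
11 | lithium (R)-1-[3,4-bis(methoxymethoxy)phenyl]-2-chloroethan-1-olate | [Li]O[C@H](c1ccc(OCOC)c(OCOC)c1)CCl | intermediate (not isolated)
12 | (S)-{2-[3,4-bis(methoxymethoxy)phenyl]-2-(lithiooxy)ethyl}lithium (same spatial arrangement as 10) | [Li]O[C@H](c1ccc(OCOC)c(OCOC)c1)C[Li] | intermediate (not isolated)
13 | dilithium salt of (3S)-3-[3,4-bis(methoxymethoxy)phenyl]-1-{3-[(E)-4-(tert-butyldimethylsilyloxy)-3-methylbut-2-en-1-yl]-2-fluoro-4-methoxyphenyl}-1-[methoxy(methyl)amino]propane-1,3-diol (mixture at C1) | COc1ccc(C(O[Li])(N(C)OC)C[C@H](O[Li])c2ccc(OCOC)c(OCOC)c2)c(F)c1C/C=C(\C)CO[Si](C)(C)C(C)(C)C | intermediate (not isolated)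
14 | lithium (S)-1-[3,4-bis(methoxymethoxy)phenyl]-3-{3-[(E)-4-(tert-butyldimethylsilyloxy)-3-methylbut-2-en-1-yl]-2-fluoro-4-methoxyphenyl}-3-oxopropan-1-olate | COc1ccc(C(=O)C[C@H](O[Li])c2ccc(OCOC)c(OCOC)c2)c(F)c1C/C=C(\C)CO[Si](C)(C)C(C)(C)C | intermediate (not isolated)
15 | (S)-2-[3,4-bis(methoxymethoxy)phenyl]-8-[(E)-4-(tert-butyldimethylsilyloxy)-3-methylbut-2-en-1-yl]-7-methoxychroman-4-one | COc1ccc2c(c1C/C=C(\C)CO[Si](C)(C)C(C)(C)C)O[C@H](c1ccc(OCOC)c(OCOC)c1)CC2=O | intermediate
16 | (S)-2-(3,4-dihydroxyphenyl)-8-[(E)-4-hydroxy-3-methylbut-2-en-1-yl]-7-methoxychroman-4-one | COc1ccc2c(c1C/C=C(\C)CO)O[C@H](c1ccc(O)c(O)c1)CC2=O | target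

## Step count and risks

Total step count: 8. Longest linear sequence: 6 steps (1, 2, 3, 4, 7, 8).

**Step 7.** The C,O-dilithio reagent 12 may lose Li2O by β-elimination to the styrene before it meets 7, or the reductive lithiation may attack other groups. Dehydration of 14 may also compete with ring closure. The fallback reverses the polarity of the C3–C4 bond construction (Corey–Seebach umpolung) and sets out from 5 and 10. Bromide 5 would be lithiated (n-BuLi, THF, −78 °C, via 6) and formylated with DMF to 3-[(E)-4-(tert-butyldimethylsilyloxy)-3-methylbut-2-en-1-yl]-2-fluoro-4-methoxybenzaldehyde F1. Propane-1,3-dithiol with catalytic iodine in CH2Cl2 would convert F1 into the 2-aryl-1,3-dithiane F2, which n-BuLi (THF, −78 to −20 °C) would turn into the 2-lithio-1,3-dithiane F3. Chlorohydrin 10 would be closed with K2CO3 in MeOH to (R)-2-[3,4-bis(methoxymethoxy)phenyl]oxirane F4, with the C2–O bond untouched. F3 should open F4 at the terminal carbon to give the hydroxy dithiane F5. Dethioketalisation (MeI, CaCO3, MeCN/H2O) would release the β-hydroxy ketone F6, the neutral form of 14. F6 would then be cyclised separately by SNAr (K2CO3, DMF, 40 °C), where base and temperature can be tuned, and the route comes back at 15.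

**Step 2.** The allylic oxidation may stall or run on to the enal, and selenium by-products may complicate isolation. The fallback builds the oxidised chain by olefin metathesis and sets out from 1. Aryllithium 2 (LiN(i-Pr)2, THF, −78 °C) would be allylated with allyl bromide under CuBr·SMe2 catalysis to 1-bromo-2-fluoro-4-methoxy-3-(prop-2-en-1-yl)benzene F7. Cross-metathesis of F7 with methacrolein (second-generation Hoveyda–Grubbs catalyst, CH2Cl2, 40 °C) should give the E-configured enal (E)-4-(3-bromo-2-fluoro-6-methoxyphenyl)-2-methylbut-2-enal F8. Luche reduction (NaBH4, CeCl3·7H2O, MeOH, 0 °C) would then return the route at 4.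

**Step 1.** The ortho-fluoroaryllithium 2 may lose LiF to an aryne on warming before it couples, or the copper-mediated substitution may occur at the tertiary terminus of the prenyl unit (SN2′). The fallback replaces the organocopper substitution by a palladium-catalysed cross-coupling and sets out from 1. Aryllithium 2 would be quenched at −78 °C with iodine to 1-bromo-2-fluoro-3-iodo-4-methoxybenzene F9. Stille coupling of F9 at the more reactive C–I bond with tributyl(3-methylbut-2-en-1-yl)stannane (Pd(PPh3)4, DMF, 80 °C) should give the linear prenyl arene, and the route comes back at 3.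

## Further compounds

F1 | step 7 | 3-[(E)-4-(tert-butyldimethylsilyloxy)-3-methylbut-2-en-1-yl]-2-fluoro-4-methoxybenzaldehyde | COc1ccc(C=O)c(F)c1C/C=C(\C)CO[Si](C)(C)C(C)(C)C
F2 | step 7 | 2-{3-[(E)-4-(tert-butyldimethylsilyloxy)-3-methylbut-2-en-1-yl]-2-fluoro-4-methoxyphenyl}-1,3-dithiane | COc1ccc(C2SCCCS2)c(F)c1C/C=C(\C)CO[Si](C)(C)C(C)(C)C
F3 | step 7 | 2-lithio-2-{3-[(E)-4-(tert-butyldimethylsilyloxy)-3-methylbut-2-en-1-yl]-2-fluoro-4-methoxyphenyl}-1,3-dithiane | COc1ccc(C2([Li])SCCCS2)c(F)c1C/C=C(\C)CO[Si](C)(C)C(C)(C)C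
F4 | step 7 | (R)-2-[3,4-bis(methoxymethoxy)phenyl]oxirane | O1[C@H](c2ccc(OCOC)c(OCOC)c2)C1
F5 | step 7 | (S)-1-[3,4-bis(methoxymethoxy)phenyl]-2-(2-{3-[(E)-4-(tert-butyldimethylsilyloxy)-3-methylbut-2-en-1-yl]-2-fluoro-4-methoxyphenyl}-1,3-dithian-2-yl)ethan-1-ol | COc1ccc(C2(C[C@H](O)c3ccc(OCOC)c(OCOC)c3)SCCCS2)c(F)c1C/C=C(\C)CO[Si](C)(C)C(C)(C)C
F6 | step 7 | (S)-3-[3,4-bis(methoxymethoxy)phenyl]-1-{3-[(E)-4-(tert-butyldimethylsilyloxy)-3-methylbut-2-en-1-yl]-2-fluoro-4-methoxyphenyl}-3-hydroxypropan-1-one | COc1ccc(C(=O)C[C@H](O)c2ccc(OCOC)c(OCOC)c2)c(F)c1C/C=C(\C)CO[Si](C)(C)C(C)(C)C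
F7 | step 2 | 1-bromo-2-fluoro-4-methoxy-3-(prop-2-en-1-yl)benzene | COc1ccc(Br)c(F)c1CC=C
F8 | step 2 | (E)-4-(3-bromo-2-fluoro-6-methoxyphenyl)-2-methylbut-2-enal | COc1ccc(Br)c(F)c1C/C=C(\C)C=O
F9 | step 1 | 1-bromo-2-fluoro-3-iodo-4-methoxybenzene | COc1ccc(Br)c(F)c1I
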